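**Plan**

- Retrosynthesis: the allyl ester C–O bond and the two aryl–CHO bonds (C3 of each ring) are cut first, then the two MOM ethers. Ring B is opened at its C1–C6 bond (aldol) together with the ester bond made by ketene capture, giving a diketo-dioxinone. This is cut at the C4–C5 bond of the chain (Claisen) and at the O–CH2 bond of the glycolyl ester.
- Enabling feature: ring B (C1 carboxyl, C2 and C4 hydroxyls, C6 CH2O) is an orsellinate-type resorcylate. Its carbons C1–C6 map onto C2–C7 of a 3,5,7-trioxooctanoate whose C8 carries the ring A acyloxy group.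
- Forward: ring A comes ready-made from methyl orsellinate (protected, saponified, O-alkylated to a Weinreb amide). The chain is joined by Claisen condensation with the dianion of an acetonyl dioxinone. Ring B then arises by ketene capture and aldol aromatisation, and MOM removal, twofold formylation and deallylation finish the route.
- Stereochemistry: the target has no stereocentre; the two centres of the transient aldol are erased on aromatisation.

Key step: step 6

Assumption: both orsellinate-type rings are taken to formylate at C3, between the two hydroxyls, as simple orsellinate esters do under TiCl4/Cl2CHOMe.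

**Route**

Step 1
Reactants: 1 methyl orsellinate (methyl 2,4-dihydroxy-6-methylbenzoate)
Product: 2 methyl 2,4-bis(methoxymethoxy)-6-methylbenzoate
Conditions: NaH (2.5 equiv), MOMCl (2.5 equiv), DMF, 0 °C to rt
Reagents that add atoms: chloromethyl methyl ether, COCCl
Why: Williamson etherification of both sodium phenoxides with the α-chloro ether is fast in DMF, and full deprotonation by NaH overcomes the hydrogen bond that ties the 2-hydroxyl to the ester carbonyl.

Step 2
Reactants: 2 methyl 2,4-bis(methoxymethoxy)-6-methylbenzoate
Product: 3 2,4-bis(methoxymethoxy)-6-methylbenzoic acid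
Conditions: KOH (excess), MeOH/H2O, reflux; then cold 1 M HCl to pH 4, 0 °C
Reagents that add atoms: potassium hydroxide, [K+].[OH-]
Why: Saponification of the di-ortho-substituted methyl ester needs forcing hydroxide, which the base-stable MOM acetals tolerate, and a brief cold acidification to pH 4 frees the acid without cleaving them.

Step 3
Reactants: 3 2,4-bis(methoxymethoxy)-6-methylbenzoic acid; 4 2-chloro-N-methoxy-N-methylacetamide
Product: 5 2-[methoxy(methyl)amino]-2-oxoethyl 2,4-bis(methoxymethoxy)-6-methylbenzoate
Conditions: K2CO3 (1.5 equiv), NaI (0.1 equiv), DMF, 50 °C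
Reagents that add atoms: none
Why: SN2 O-alkylation of the potassium carboxylate by the α-halo amide (iodide-assisted) is not slowed by the shielding of the carboxyl carbon and installs the glycolyl carbon and a Weinreb amide acyl donor in one operation.

Step 4
Reactants: 6 2,2,6-trimethyl-4H-1,3-dioxin-4-one
Product: 7 2,2-dimethyl-6-(2-oxopropyl)-4H-1,3-dioxin-4-one
Conditions: LiN(SiMe3)2 (1.0 equiv), THF, −78 °C; AcCl (0.5 equiv), −78 °C; AcOH quench
Reagents that add atoms: acetyl chloride, CC(=O)Cl
Why: Kinetic γ-deprotonation gives the extended lithium dienolate, which is C-acylated at the exocyclic carbon (vinylogous Claisen acylation), and half of the dienolate serves as base for the more acidic product, which protects it from a second acylation.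

Step 5
Reactants: 7 2,2-dimethyl-6-(2-oxopropyl)-4H-1,3-dioxin-4-one; 5 2-[methoxy(methyl)amino]-2-oxoethyl 2,4-bis(methoxymethoxy)-6-methylbenzoate
Product: 8 5-(2,2-dimethyl-4-oxo-4H-1,3-dioxin-6-yl)-2,4-dioxopentyl 2,4-bis(methoxymethoxy)-6-methylbenzoate
Conditions: 7 (2 equiv), LiN(iPr)2 (4.2 equiv), THF, −78 °C; then 5 (1 equiv), −78 to −40 °C; AcOH quench
Reagents that add atoms: none
Why: In this crossed Claisen condensation the dianion of 7 reacts through its terminal carbanion with the Weinreb amide, whose chelated tetrahedral lithium adduct persists until the quench so that neither over-addition nor proton transfer from the acidic 1,3-diketone interferes, while the di-ortho-substituted aroyl ester is too hindered to be attacked.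

Step 6
Reactants: 8 5-(2,2-dimethyl-4-oxo-4H-1,3-dioxin-6-yl)-2,4-dioxopentyl 2,4-bis(methoxymethoxy)-6-methylbenzoate; 9 allyl alcohol
Product: 13 allyl 6-{[2,4-bis(methoxymethoxy)-6-methylbenzoyl]oxymethyl}-2,4-dihydroxybenzoate, via acylketene 10 (not isolated), via allyl triketo ester 11 (not isolated), via cyclic aldol 12 (not isolated)
Conditions: 9 (5 equiv), PhMe, 110 °C (sealed tube); concentrate; Cs2CO3 (2 equiv), iPrOH/CH2Cl2, rt; then AcOH, rt
Reagents that add atoms: none
Why: Heating cleaves the dioxinone by retro-(4+2) cycloreversion into acetone and acylketene 10, which allyl alcohol captures at the ketene carbon to give triketo ester 11; Cs2CO3 then forms the β-keto ester enolate at chain C2, which adds to the C7 ketone (cyclic aldol 12), and loss of water with enolisation of the C3 and C5 ketones gives the arene. The closest known reaction type is the ketene-capture and aldol aromatisation of diketo-dioxinones used to make resorcylate esters. Ring B closes through the C2–C7 bond of the chain (C1–C6 of the arene) in a 6-(enolendo)-exo-trig aldol mode, which is stereoelectronically allowed. No lasting stereocentre is formed, because both centres of 12 become sp2 on aromatisation. The C2-to-C7 aldol must win over capture of the ketene by the C5 enol oxygen (pyranone), over Claisen attack of C6 on the ester and over aldol attack of C8 on the C3 ketone: excess allyl alcohol present during thermolysis counters the first, the low electrophilicity of the ester towards a carbonate-generated enolate the second, and the far higher acidity of doubly activated C2 compared with C8 the third, while enolisation at the still more acidic C4 and C6 is reversible and leads only to strained rings or to the slow Claisen path, so that only the C2–C7 route is drained by irreversible aromatisation. The C7 ketone is the most electrophilic carbonyl because of its α-acyloxy group, and the di-ortho-substituted aroyl ester, which has no α-hydrogen and resists acyl shift, keeps the benzylic oxygen acylated so that no phthalide can form.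

Step 7
Reactants: 13 allyl 6-{[2,4-bis(methoxymethoxy)-6-methylbenzoyl]oxymethyl}-2,4-dihydroxybenzoate
Product: 14 allyl 6-{[(2,4-dihydroxy-6-methylbenzoyl)oxy]methyl}-2,4-dihydroxybenzoate
Conditions: HCl (1.25 M in MeOH), CH2Cl2, rt to 40 °C
Reagents that add atoms: none
Why: Acid-catalysed acetal methanolysis removes both aryl MOM ethers as dimethoxymethane, while the two di-ortho-substituted aryl esters resist acid transesterification and the benzylic oxygen, acylated and meta to both ring B hydroxyls, can neither lactonise nor ionise.

Step 8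
Reactants: 14 allyl 6-{[(2,4-dihydroxy-6-methylbenzoyl)oxy]methyl}-2,4-dihydroxybenzoate
Product: 15 allyl 3-formyl-6-{[(3-formyl-2,4-dihydroxy-6-methylbenzoyl)oxy]methyl}-2,4-dihydroxybenzoate
Conditions: Cl2CHOMe (4 equiv), TiCl4 (6 equiv), CH2Cl2, −10 °C to rt; then ice/1 M HCl
Reagents that add atoms: dichloromethyl methyl ether, COC(Cl)Cl; water, O
Why: In this Rieche formylation TiCl4 binds the phenol oxygens and delivers the chloro(methoxy)methyl cation to C3 of each ring, the position ortho to both hydroxyls, as in the conversion of simple orsellinate esters into haematommates, and the first formyl group deactivates each ring so that one aldehyde per ring results after hydrolysis.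

Step 9
Reactants: 15 allyl 3-formyl-6-{[(3-formyl-2,4-dihydroxy-6-methylbenzoyl)oxy]methyl}-2,4-dihydroxybenzoate
Product: 16 barbatolic acid (3-formyl-6-{[(3-formyl-2,4-dihydroxy-6-methylbenzoyl)oxy]methyl}-2,4-dihydroxybenzoic acid)
Conditions: Pd(PPh3)4 (5 mol %, zerovalent palladium), p-TolSO2Na (1.2 equiv), THF/MeOH, rt; then 1 M HCl to pH 2
Reagents that add atoms: none
Why: In this Tsuji–Trost deallylation zerovalent palladium ionises only the allyl ester to a π-allyl complex, the soft sulfinate removes the allyl group irreversibly as a sulfone, and the aldehydes, the phenols and the benzylic aroyl ester, which would not survive hydrogenolysis or saponification, stay intact.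

**Compound list**

1 | methyl orsellinate (methyl 2,4-dihydroxy-6-methylbenzoate) | COC(=O)c1c(C)cc(O)cc1O | starting material
2 | methyl 2,4-bis(methoxymethoxy)-6-methylbenzoate | COC(=O)c1c(C)cc(OCOC)cc1OCOC | intermediate
3 | 2,4-bis(methoxymethoxy)-6-methylbenzoic acid | Cc1cc(OCOC)cc(OCOC)c1C(=O)O | intermediate
4 | 2-chloro-N-methoxy-N-methylacetamide | CON(C)C(=O)CCl | starting material
5 | 2-[methoxy(methyl)amino]-2-oxoethyl 2,4-bis(methoxymethoxy)-6-methylbenzoate | CON(C)C(=O)COC(=O)c1c(C)cc(OCOC)cc1OCOC | intermediate
6 | 2,2,6-trimethyl-4H-1,3-dioxin-4-one | CC1=CC(=O)OC(C)(C)O1 | starting material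
7 | 2,2-dimethyl-6-(2-oxopropyl)-4H-1,3-dioxin-4-one | CC(=O)CC1=CC(=O)OC(C)(C)O1 | intermediate
8 | 5-(2,2-dimethyl-4-oxo-4H-1,3-dioxin-6-yl)-2,4-dioxopentyl 2,4-bis(methoxymethoxy)-6-methylbenzoate | CC1(C)OC(=O)C=C(CC(=O)CC(=O)COC(=O)c2c(C)cc(OCOC)cc2OCOC)O1 | intermediate
9 | allyl alcohol | C=CCO | starting material
10 | acylketene, 2,4,6,8-tetraoxooct-7-en-1-yl 2,4-bis(methoxymethoxy)-6-methylbenzoate | O=C=CC(=O)CC(=O)CC(=O)COC(=O)c1c(C)cc(OCOC)cc1OCOC | intermediate
11 | allyl 8-{[2,4-bis(methoxymethoxy)-6-methylbenzoyl]oxy}-3,5,7-trioxooctanoate | C=CCOC(=O)CC(=O)CC(=O)CC(=O)COC(=O)c1c(C)cc(OCOC)cc1OCOC | intermediate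
12 | allyl 2-{[2,4-bis(methoxymethoxy)-6-methylbenzoyl]oxymethyl}-2-hydroxy-4,6-dioxocyclohexane-1-carboxylate (mixture of stereoisomers, both centres lost on aromatisation) | C=CCOC(=O)C1C(=O)CC(=O)CC1(O)COC(=O)c1c(C)cc(OCOC)cc1OCOC | intermediate
13 | allyl 6-{[2,4-bis(methoxymethoxy)-6-methylbenzoyl]oxymethyl}-2,4-dihydroxybenzoate | C=CCOC(=O)c1c(O)cc(O)cc1COC(=O)c1c(C)cc(OCOC)cc1OCOC | intermediate
14 | allyl 6-{[(2,4-dihydroxy-6-methylbenzoyl)oxy]methyl}-2,4-dihydroxybenzoate | C=CCOC(=O)c1c(O)cc(O)cc1COC(=O)c1c(C)cc(O)cc1O | intermediate
15 | allyl 3-formyl-6-{[(3-formyl-2,4-dihydroxy-6-methylbenzoyl)oxy]methyl}-2,4-dihydroxybenzoate | C=CCOC(=O)c1c(O)c(C=O)c(O)cc1COC(=O)c1c(C)cc(O)c(C=O)c1O | intermediate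
16 | barbatolic acid | Cc1cc(O)c(C=O)c(O)c1C(=O)OCc1cc(O)c(C=O)c(O)c1C(=O)O | target

**Count and risks**

Total step count: 9. Longest linear sequence: 8 steps (steps 1, 2, 3, 5, 6, 7, 8, 9); step 4 is a one-step side branch.

The three steps most likely to fail:

Step 6. The acylketene may be captured internally by the enol oxygen at C5 before allyl alcohol adds, closing a 4-hydroxy-2-pyranone. Alternatively, the aroyl group may shift onto the tertiary hydroxyl of the aldol and then be expelled as aroate during aromatisation, which would strip ring A. The fallback sets out from 8 and comes back at 13, and it generates no ketene. Compound 8 is stirred with Et3N in CH2Cl2 at room temperature so that the dioxinone itself acts as the vinylogous enolate. Its ring carbon next to the carbonyl adds to the terminal ketone (the same ring B bond), and dehydration gives the acetonide-masked resorcylate (7-hydroxy-2,2-dimethyl-4-oxo-4H-1,3-benzodioxin-5-yl)methyl 2,4-bis(methoxymethoxy)-6-methylbenzoate F1. The benzodioxinone is then opened by allyl alcohol with K2CO3 (alkoxide transesterification with loss of acetone), which gives 13.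

Step 8. Formylation may occur at C5 on one or both rings, a ring may be formylated twice, or the chloro(methoxy)methyl cation may add to the allyl alkene. The fallback sets out from 14 and comes back at 15, and it enforces the position through the free chelated hydroxyl. The two non-chelated 4-hydroxyls are protected selectively (MOMCl, iPr2NEt, CH2Cl2, 0 °C) to give allyl 2-hydroxy-6-{[2-hydroxy-4-(methoxymethoxy)-6-methylbenzoyl]oxymethyl}-4-(methoxymethoxy)benzoate F2. Magnesium-phenoxide-directed ortho formylation (Casnati–Skattebøl; MgCl2, Et3N, paraformaldehyde, MeCN, reflux) can then only take place next to each free 2-hydroxyl, that is at C3, giving allyl 3-formyl-6-{[3-formyl-2-hydroxy-4-(methoxymethoxy)-6-methylbenzoyl]oxymethyl}-2-hydroxy-4-(methoxymethoxy)benzoate F3. HCl in MeOH removes the two MOM ethers to give 15.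

Step 5. The dianion may abstract a proton from the α-acyloxy CH2 of the Weinreb amide instead of adding to it, which would return both partners. The fallback sets out from 3 and comes back at 8, and it uses an aldehyde electrophile at a lower oxidation level. Acid 3 is alkylated with allyl bromide (K2CO3, DMF) to allyl 2,4-bis(methoxymethoxy)-6-methylbenzoate F4. Lemieux–Johnson cleavage (OsO4 cat., NaIO4, 2,6-lutidine, dioxane/H2O) gives 2-oxoethyl 2,4-bis(methoxymethoxy)-6-methylbenzoate F5. Aldol addition of the dianion of 7 (LiN(iPr)2, THF, −78 °C), which is much faster than proton transfer, gives racemic 5-(2,2-dimethyl-4-oxo-4H-1,3-dioxin-6-yl)-2-hydroxy-4-oxopentyl 2,4-bis(methoxymethoxy)-6-methylbenzoate F6. Dess–Martin oxidation of the β-hydroxy ketone in CH2Cl2 then gives 8.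

**Further compounds**

F1 | step 6 | (7-hydroxy-2,2-dimethyl-4-oxo-4H-1,3-benzodioxin-5-yl)methyl 2,4-bis(methoxymethoxy)-6-methylbenzoate | CC1(C)OC(=O)c2c(COC(=O)c3c(C)cc(OCOC)cc3OCOC)cc(O)cc2O1
F2 | step 8 | allyl 2-hydroxy-6-{[2-hydroxy-4-(methoxymethoxy)-6-methylbenzoyl]oxymethyl}-4-(methoxymethoxy)benzoate | C=CCOC(=O)c1c(O)cc(OCOC)cc1COC(=O)c1c(C)cc(OCOC)cc1O
F3 | step 8 | allyl 3-formyl-6-{[3-formyl-2-hydroxy-4-(methoxymethoxy)-6-methylbenzoyl]oxymethyl}-2-hydroxy-4-(methoxymethoxy)benzoate | C=CCOC(=O)c1c(O)c(C=O)c(OCOC)cc1COC(=O)c1c(C)cc(OCOC)c(C=O)c1O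
F4 | step 5 | allyl 2,4-bis(methoxymethoxy)-6-methylbenzoate | C=CCOC(=O)c1c(C)cc(OCOC)cc1OCOC
F5 | step 5 | 2-oxoethyl 2,4-bis(methoxymethoxy)-6-methylbenzoate | O=CCOC(=O)c1c(C)cc(OCOC)cc1OCOC
F6 | step 5 | 5-(2,2-dimethyl-4-oxo-4H-1,3-dioxin-6-yl)-2-hydroxy-4-oxopentyl 2,4-bis(methoxymethoxy)-6-methylbenzoate (racemic) | CC1(C)OC(=O)C=C(CC(=O)CC(O)COC(=O)c2c(C)cc(OCOC)cc2OCOC)O1
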